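**Assumption:** the target has no stereocentre and no stereogenic axis (both trihydroxyphenyl rings are symmetric about their biaryl bonds), so it is achiral and needs no enantiocontrol. Intermediates 10 and 12 carry stereocentres as mixtures that vanish when ring C aromatizes. Ring letters: A = terminal 3,5-dihydroxyphenoxy ring, B = central bis-aryloxy ring, C = hexasubstituted ring, D and E = the two 2,4,6-trihydroxyphenyl rings. Compounds 1, 2, 6 and 8 are taken as commercial.

## Retrosynthetic overview

1. Target 14 comes from 13 by tenfold O-demethylation; ring C of 13 already carries its three free OH groups.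
2. Ring C is not cross-coupled but built last: a polyketide-type Claisen cyclization of the linear 3,5-diketo ester 12 closes the C–C bond and aromatizes. The hindered B–O–C ether and both biaryl bonds enter as sp3 C–O and C–aryl bonds.
3. 12 comes from γ-acylation of the dianion of β-keto ester 10 (rings D and E, Claisen dimer of methyl 2,4,6-trimethoxyphenylacetate) with Weinreb amide 7.
4. 7 comes from phenol 5 and chloroacetamide 6; 5 comes from Ullmann coupling of 1 with 2, then Baeyer–Villiger oxidation.
5. Ring order: A, B, D and E are bought as arenes; ring C is the only ring formed (step 7).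

## Route

Step 1
Reactants: 1 2-bromo-3,5-dimethoxybenzaldehyde; 2 3,5-dimethoxyphenol
Product: 3 2-(3,5-dimethoxyphenoxy)-3,5-dimethoxybenzaldehyde
Conditions: CuI (10 mol %), N,N-dimethylglycine (30 mol %), Cs2CO3 (2 equiv), 1,4-dioxane, 100 °C
Reagents that add atoms: none
Why: Ullmann-type copper-catalysed C–O coupling, in which the ortho-formyl group activates the C–Br bond and the unhindered phenol 2 is a good nucleophile; no stereocentre is formed.

Step 2
Reactants: 3 2-(3,5-dimethoxyphenoxy)-3,5-dimethoxybenzaldehyde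
Product: 5 2-(3,5-dimethoxyphenoxy)-3,5-dimethoxyphenol, via aryl formate 4 (not isolated)
Conditions: mCPBA (1.3 equiv), CH2Cl2, 0 °C to rt; aq NaHCO3 wash; then K2CO3 (cat.), MeOH, rt
Reagents that add atoms: mCPBA (3-chloroperoxybenzoic acid), OOC(=O)c1cccc(Cl)c1
Why: Baeyer–Villiger (Dakin-type) oxidation, in which the ortho-aryloxy lone pair favours aryl over hydride migration, followed by base-catalysed methanolysis of the formate; no stereocentre is formed.

Step 3
Reactants: 5 2-(3,5-dimethoxyphenoxy)-3,5-dimethoxyphenol; 6 2-chloro-N-methoxy-N-methylacetamide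
Product: 7 2-[2-(3,5-dimethoxyphenoxy)-3,5-dimethoxyphenoxy]-N-methoxy-N-methylacetamide
Conditions: K2CO3 (2 equiv), NaI (10 mol %), DMF, 50 °C
Reagents that add atoms: none
Why: Williamson ether synthesis (iodide-assisted SN2 on an α-chloro amide); this easy sp3 C–O bond later becomes the hindered B–O–C diaryl ether, and no stereocentre is formed.

Step 4
Reactants: 8 2-(2,4,6-trimethoxyphenyl)acetic acid
Product: 9 methyl 2-(2,4,6-trimethoxyphenyl)acetate
Conditions: MeOH, H2SO4 (cat.), reflux
Reagents that add atoms: methanol, CO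
Why: Fischer esterification driven by the large excess of methanol; no stereocentre is formed.

Step 5
Reactants: 9 methyl 2-(2,4,6-trimethoxyphenyl)acetate (2 equiv)
Product: 10 methyl 3-oxo-2,4-bis(2,4,6-trimethoxyphenyl)butanoate (racemic)
Conditions: t-BuOK (1.2 equiv per 2 equiv of 9), THF, rt to 60 °C; then 1 M HCl
Reagents that add atoms: none
Why: Claisen self-condensation pulled to completion by deprotonation of the β-keto ester product; the new C2 stereocentre is racemic and is erased in step 7.

Step 6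
Reactants: 10 methyl 3-oxo-2,4-bis(2,4,6-trimethoxyphenyl)butanoate (1.3 equiv); 7 2-[2-(3,5-dimethoxyphenoxy)-3,5-dimethoxyphenoxy]-N-methoxy-N-methylacetamide
Product: 12 methyl 6-[2-(3,5-dimethoxyphenoxy)-3,5-dimethoxyphenoxy]-3,5-dioxo-2,4-bis(2,4,6-trimethoxyphenyl)hexanoate (mixture of diastereomers and enol tautomers), via dilithio dianion 11 (not isolated)
Conditions: LiN(i-Pr)2 (LDA, 2.1 equiv per 10), THF, −78 to 0 °C; then 7, −78 to −20 °C; 1 M HCl
Reagents that add atoms: none
Why: Harris–Weiler γ-acylation of a β-keto ester dianion, in which the more basic benzylic γ-carbanion attacks the Weinreb amide and the acylation stops at the ketone stage; the new C4 stereocentre forms as a mixture that is erased in step 7.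

Step 7
Reactants: 12 methyl 6-[2-(3,5-dimethoxyphenoxy)-3,5-dimethoxyphenoxy]-3,5-dioxo-2,4-bis(2,4,6-trimethoxyphenyl)hexanoate
Product: 13 2-[2-(3,5-dimethoxyphenoxy)-3,5-dimethoxyphenoxy]-4,6-bis(2,4,6-trimethoxyphenyl)benzene-1,3,5-triol
Conditions: NaOMe (6 equiv), MeOH/diglyme, 110 °C (sealed tube), Ar; then 1 M HCl, 0 °C
Reagents that add atoms: none
Why: Proposed new method: under equilibrating methoxide conditions any O-acylation (lactone) or retro-Claisen channel is reversible, whereas 6-exo-trig attack of the C6 α-aryloxy ketone carbanion on the C1 ester gives a cyclohexane-1,3,5-trione that tautomerizes irreversibly to the aromatic phloroglucinol salt, so the system funnels to ring C and both old stereocentres disappear; the closest known reaction type is the base-mediated intramolecular Claisen (Dieckmann-type) cyclization of 3,5-dioxohexanoate esters to phloroglucinol, the chemical counterpart of the triketide cyclization in phloroglucinol biosynthesis.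

Step 8
Reactants: 13 2-[2-(3,5-dimethoxyphenoxy)-3,5-dimethoxyphenoxy]-4,6-bis(2,4,6-trimethoxyphenyl)benzene-1,3,5-triol
Product: 14 2-[2-(3,5-dihydroxyphenoxy)-3,5-dihydroxyphenoxy]-4,6-bis(2,4,6-trihydroxyphenyl)benzene-1,3,5-triol (CNP0228669.0)
Conditions: BBr3 (30 equiv), CH2Cl2, −78 °C to rt; H2O, 0 °C; Sephadex LH-20 (degassed MeOH)
Reagents that add atoms: none
Why: Lewis-acid-mediated aryl methyl ether cleavage with BBr3 removes all ten O-methyl groups by bromide SN2 at methyl, while diaryl ether and biaryl bonds are inert; the product is achiral.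

## Compound list

1 | 2-bromo-3,5-dimethoxybenzaldehyde | COc1cc(C=O)c(Br)c(OC)c1 | starting material
2 | 3,5-dimethoxyphenol | COc1cc(O)cc(OC)c1 | starting material
3 | 2-(3,5-dimethoxyphenoxy)-3,5-dimethoxybenzaldehyde | COc1cc(C=O)c(Oc2cc(OC)cc(OC)c2)c(OC)c1 | intermediate
4 | 2-(3,5-dimethoxyphenoxy)-3,5-dimethoxyphenyl formate (not isolated) | COc1cc(OC=O)c(Oc2cc(OC)cc(OC)c2)c(OC)c1 | intermediate
5 | 2-(3,5-dimethoxyphenoxy)-3,5-dimethoxyphenol | COc1cc(O)c(Oc2cc(OC)cc(OC)c2)c(OC)c1 | intermediate
6 | 2-chloro-N-methoxy-N-methylacetamide | CON(C)C(=O)CCl | starting material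
7 | 2-[2-(3,5-dimethoxyphenoxy)-3,5-dimethoxyphenoxy]-N-methoxy-N-methylacetamide | CON(C)C(=O)COc1cc(OC)cc(OC)c1Oc1cc(OC)cc(OC)c1 | intermediate
8 | 2-(2,4,6-trimethoxyphenyl)acetic acid | COc1cc(OC)c(CC(=O)O)c(OC)c1 | starting material
9 | methyl 2-(2,4,6-trimethoxyphenyl)acetate | COC(=O)Cc1c(OC)cc(OC)cc1OC | intermediate
10 | methyl 3-oxo-2,4-bis(2,4,6-trimethoxyphenyl)butanoate (racemic) | COC(=O)C(C(=O)Cc1c(OC)cc(OC)cc1OC)c1c(OC)cc(OC)cc1OC | intermediate
11 | dilithio α,γ-dianion of 10 (C2 enolate and C4 benzylic carbanion; not isolated) | [Li+].[Li+].COC(=O)C(=C([O-])[CH-]c1c(OC)cc(OC)cc1OC)c1c(OC)cc(OC)cc1OC | intermediate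
12 | methyl 6-[2-(3,5-dimethoxyphenoxy)-3,5-dimethoxyphenoxy]-3,5-dioxo-2,4-bis(2,4,6-trimethoxyphenyl)hexanoate (diastereomer and tautomer mixture) | COC(=O)C(c1c(OC)cc(OC)cc1OC)C(=O)C(c1c(OC)cc(OC)cc1OC)C(=O)COc1cc(OC)cc(OC)c1Oc1cc(OC)cc(OC)c1 | intermediate
13 | 2-[2-(3,5-dimethoxyphenoxy)-3,5-dimethoxyphenoxy]-4,6-bis(2,4,6-trimethoxyphenyl)benzene-1,3,5-triol | COc1cc(OC)cc(Oc2c(OC)cc(OC)cc2Oc2c(O)c(-c3c(OC)cc(OC)cc3OC)c(O)c(-c3c(OC)cc(OC)cc3OC)c2O)c1 | intermediate
14 | 2-[2-(3,5-dihydroxyphenoxy)-3,5-dihydroxyphenoxy]-4,6-bis(2,4,6-trihydroxyphenyl)benzene-1,3,5-triol (achiral) | Oc1cc(O)cc(Oc2c(O)cc(O)cc2Oc2c(O)c(-c3c(O)cc(O)cc3O)c(O)c(-c3c(O)cc(O)cc3O)c2O)c1 | target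

## Step count and risks

Total steps: 8. Longest linear sequence: 6 (steps 1, 2, 3, 6, 7, 8).

**Step 7 (highest risk).** The Claisen ring closure must outrun lactonization and happen on a substrate whose ester is deactivated as part of an enolate, next to two mesityl-like aryl groups. The fallback sets out from 8 and 5 and comes back at 13; it closes ring C from the other side in a [3+3] double Claisen, with the two benzylic carbons as nucleophiles and an aryloxymalonate as the bis-electrophile. Acid 8 is self-condensed with DCC and DMAP in CH2Cl2 (decarboxylative ketonization) to 1,3-bis(2,4,6-trimethoxyphenyl)propan-2-one F1. Phenol 5 is alkylated with dimethyl chloromalonate (K2CO3, acetone, 50 °C) to dimethyl 2-[2-(3,5-dimethoxyphenoxy)-3,5-dimethoxyphenoxy]propanedioate F2. F1 and F2 are then heated with t-BuOK in diglyme at 120 °C while methanol distils off, and acid work-up gives 13.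

**Step 6.** The hindered γ-carbanion of 11 may deprotonate the α-aryloxy Weinreb amide, or fragment its N-methoxy group, instead of adding to it. The fallback sets out from 7 (with dianion 11 from 10) and comes back at 12; it replaces the acylation by an aldol addition followed by oxidation. Amide 7 is reduced with LiAlH4 (THF, −78 to 0 °C) to 2-[2-(3,5-dimethoxyphenoxy)-3,5-dimethoxyphenoxy]acetaldehyde F3. Dianion 11 adds to F3 at −78 °C to give methyl 6-[2-(3,5-dimethoxyphenoxy)-3,5-dimethoxyphenoxy]-5-hydroxy-3-oxo-2,4-bis(2,4,6-trimethoxyphenyl)hexanoate F4 as a diastereomer mixture. Dess–Martin periodinane (CH2Cl2, rt) oxidizes F4 to 12.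

**Step 8.** Ten ether cleavages must all go to completion, and the free tridecaphenol is polar and air-sensitive, so direct isolation may fail. The fallback sets out from 13 and comes back at 14; it changes the endgame from direct isolation to capture, purification and release. After the BBr3 treatment and quench, the crude polyphenol is peracetylated (Ac2O, pyridine, cat. DMAP) to the trideca-O-acetate of 14 F5, which is stable and can be purified on silica, with under-demethylated material separated and recycled. F5 is then deacetylated with HCl in MeOH (from AcCl, rt, Ar) to give 14.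

Further compounds
F1 | step 7 | 1,3-bis(2,4,6-trimethoxyphenyl)propan-2-one | COc1cc(OC)c(CC(=O)Cc2c(OC)cc(OC)cc2OC)c(OC)c1
F2 | step 7 | dimethyl 2-[2-(3,5-dimethoxyphenoxy)-3,5-dimethoxyphenoxy]propanedioate | COC(=O)C(Oc1cc(OC)cc(OC)c1Oc1cc(OC)cc(OC)c1)C(=O)OC
F3 | step 6 | 2-[2-(3,5-dimethoxyphenoxy)-3,5-dimethoxyphenoxy]acetaldehyde | O=CCOc1cc(OC)cc(OC)c1Oc1cc(OC)cc(OC)c1
F4 | step 6 | methyl 6-[2-(3,5-dimethoxyphenoxy)-3,5-dimethoxyphenoxy]-5-hydroxy-3-oxo-2,4-bis(2,4,6-trimethoxyphenyl)hexanoate (diastereomer mixture) | COC(=O)C(c1c(OC)cc(OC)cc1OC)C(=O)C(c1c(OC)cc(OC)cc1OC)C(O)COc1cc(OC)cc(OC)c1Oc1cc(OC)cc(OC)c1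
F5 | step 8 | trideca-O-acetate of 14 | CC(=O)Oc1cc(OC(C)=O)cc(Oc2c(OC(C)=O)cc(OC(C)=O)cc2Oc2c(OC(C)=O)c(-c3c(OC(C)=O)cc(OC(C)=O)cc3OC(C)=O)c(OC(C)=O)c(-c3c(OC(C)=O)cc(OC(C)=O)cc3OC(C)=O)c2OC(C)=O)c1
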